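The data are calculated with constants of no real substance, noise included.

A charge of nucleophile has to be chosen for the next run.

| flask | solid electrophile | nucleophile | remark | time |
|---|---|---|---|---|
| birch | 6.7 mM | 1.05 equiv | run made earlier |  |
| ash | 20 mM | 1.05 equiv | run made earlier |  |
| Saturday's | 10 mM | 1.10 equiv |  | 2.0 min |
| Wednesday's | 10 mM | 1.40 equiv |  | 2.0 min |
| Thursday's | 10 mM | 1.80 equiv |  | 2.0 min |

| run | time / s | solid electrophile / % | target / % |
|---|---|---|---|
| birch | 10.0 | 83 | 3 |
| birch | 20.0 | 76 | 13 |
| birch | 30.0 | 75 | 19 |
| birch | 40.0 | 69 | 22 |
| ash | 10.0 | 92 | 5 |
| ash | 20.0 | 90 | 11 |
| ash | 30.0 | 83 | 11 |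
| ash | 40.0 | 81 | 19 |

(each reading ± 2 percentage points)

- amounts and yields of target count crystals too
- given per volume of solution although it is solid: crystals, solid electrophile
- steps under discussion: nucleophile + acid set free <-> protonated nucleophile; electrophile + nucleophile -> acid set free + target; crystals <-> target; acid set free -> by-product carried off; solid electrophile <-> electrophile
- at the start none of the solid electrophile is in solution
- what has only dissolved of solid electrophile counts as not reacted

- part of the solid electrophile that has reacted (what has only dissolved counts as not reacted) at the end, Saturday's
- part of the solid electrophile that has reacted (what has only dissolved counts as not reacted) at the end, Wednesday's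
- part of the solid electrophile that has reacted (what has only dissolved counts as not reacted) at the end, Thursday's
- what raising the equivalents of nucleophile from its lowest to its highest value here does to the part of the solid electrophile that has reacted (what has only dissolved counts as not reacted) (changes below 5 percentage points count as none) (it rises / no change / it falls)

Birch and ash both carry 1.05 equiv of nucleophile, on charges of 6.7 mM and 20 mM. At 40.0 s they stand at 22% and 19% target, a gap of 3 percentage points against a scatter of 2 points on each reading. In these readings, at equal equivalents, the target percentage moves little with the charge of solid electrophile, so the equivalents are the setting to choose.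

What a further equivalent buys follows from dividing one rate by another, so that time drops out. Each target costs one nucleophile and frees one acid, and that acid takes a second nucleophile as protonated nucleophile, provided it is not carried off first:

nucleophile lost / target made = 2

Saturday's: 1.10 equiv / 2 = 55.0%

Wednesday's: 1.40 equiv / 2 = 70.0%

Thursday's: 1.80 equiv / 2 = 90.0%

This is my own reckoning of the nucleophile ceiling: the part of the solid electrophile that can react while every target costs two nucleophiles. While every target costs two nucleophiles, nucleophile is the limiting reagent, even in Thursday's. Birch's pace, 22% in 40.0 s, stretched over 2.0 min gives 66.0%, more than Saturday's ceiling, so the ceiling should count within the run. The ceiling is a limit reckoned under that cost, and it gives no yield.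

The forecast gives the part reacted: 46%, 58% and 73%, and it rises. Its ground is “each conversion may use about two nucleophiles unless acid is carried off”. Each value stands under its ceiling. Its gain from Saturday's to Thursday's, 27 points, exceeds the margin of 5 points, so on the forecast Thursday's charge is worth taking.

The flasks give 46.7%, 58.3% and 73.0%: it rises, by 26 points, and the forecast held.

    nucleophile + acid set free ⇌ protonated nucleophile, settled at all times (K = 4.00 × 10⁵ M⁻¹)
    electrophile + nucleophile → acid set free + target (k = 14.6 M⁻¹ s⁻¹)
    crystals ⇌ target, rate k3*(cs3 - [target]) while solid is left; crystals form when [target] > cs3 (solubility = 8.00 mM, k = 6.05 s⁻¹)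
    acid set free → by-product carried off (k = 0.676 s⁻¹)
    solid electrophile ⇌ electrophile, rate k5*(cs5 - [electrophile]) while solid is left; crystals form when [electrophile] > cs5 (solubility = 0.640 mM, k = 0.390 s⁻¹)

The loss of acid set free makes no difference to Saturday's answer: by-product carried off stands at 0.171 mM at 2.00 min. At 20.0 min it stands at 8.94 mM, and Saturday's has passed its ceiling at 97.7%. At the asked time Saturday's has reached 84.9% of its ceiling and Thursday's 81.1%. A neighbour flask like Saturday's, with 0.280 equiv of nucleophile, has a ceiling of 14.0% and gives 12.7%.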